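**Retrosynthetic overview**
- Cut the amide C–N bond: the target comes from 2,3-dibromo-4,5-dihydroxybenzylamine and succinic anhydride. Opening the anhydride gives the amide and the free acid together, without protecting groups.
- Make the benzylic C–N bond by functional-group interconversion: benzylamine ⇒ aldoxime ⇒ 2,3-dibromo-4,5-dihydroxybenzaldehyde.
- Cut the C2–Br bond: the dibromo aldehyde comes from commercial 3-bromo-4,5-dihydroxybenzaldehyde by bromination para to the 5-OH.
- Rings: none is formed. The benzene ring is bought complete, and the only ring event is the opening of the anhydride in the last step.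

Assumption: the target has no stereocentre and no stereogenic double bond, so it is achiral and the "single enantiomer" demand needs no action; compound 1 is taken as a catalogue chemical.

**Step 1**
Reactants: 1 3-bromo-4,5-dihydroxybenzaldehyde
Product: 2 2,3-dibromo-4,5-dihydroxybenzaldehyde
Conditions: Br2 (1.1 equiv), AcOH, rt to 45 °C, 16 h; pour into ice water, filter
Reagents that add atoms: bromine, BrBr
Why: In this electrophilic aromatic bromination (SEAr) the 4-OH has all its ortho and para sites blocked, so the 5-OH alone directs and attack para to it (C2) beats the ortho site C6, as when 5-bromovanillin gives 5,6-dibromovanillin, while CHO and Br keep the catechol too electron-poor to oxidise to the quinone and about one equivalent of Br2 holds back the tribromide; no stereocentre is formed.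

**Step 2**
Reactants: 2 2,3-dibromo-4,5-dihydroxybenzaldehyde
Product: 4 2,3-dibromo-4,5-dihydroxybenzylamine, via aldoxime 3 (not isolated)
Conditions: 50% aq NH2OH (1.2 equiv), EtOH, rt, 2 h; then AcOH (EtOH–AcOH 1:1), Zn dust (6 equiv), 0 °C to rt, 3 h, N2; filter, neutral aqueous work-up, use at once
Reagents that add atoms: hydroxylamine, NO
Why: Oxime condensation followed in the same flask by dissolving-metal reduction (Zn/AcOH) cleaves the N–O bond and saturates the C=N bond to give only the primary amine, without the dibenzylamine that troubles direct reductive amination using ammonia, and aryl C–Br bonds and the catechol should tolerate Zn in AcOH at rt; no stereocentre is formed and the geometry of 3 disappears in the product.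

**Step 3**
Reactants: 4 2,3-dibromo-4,5-dihydroxybenzylamine; 5 succinic anhydride
Product: 6 4-[(2,3-dibromo-4,5-dihydroxybenzyl)amino]-4-oxobutanoic acid (target)
Conditions: 5 (1.05 equiv), THF–DMF 4:1, N2, 0 °C to rt, 4 h; dilute with water, acidify to pH 2–3, extract (EtOAc), crystallise
Reagents that add atoms: none
Why: Aminolysis (ring opening) of a cyclic anhydride is a pure addition in which the primary benzylic amine reacts far faster than the two electron-poor phenols, and at rt the amic acid does not close to the imide, so the C–Br bonds and the catechol stay untouched; no stereocentre is formed.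

**Compound list**
1 | 3-bromo-4,5-dihydroxybenzaldehyde | O=Cc1cc(O)c(O)c(Br)c1 | starting material
2 | 2,3-dibromo-4,5-dihydroxybenzaldehyde | O=Cc1cc(O)c(O)c(Br)c1Br | intermediate
3 | (E)-2,3-dibromo-4,5-dihydroxybenzaldehyde oxime | O/N=C/c1cc(O)c(O)c(Br)c1Br | intermediate
4 | 2,3-dibromo-4,5-dihydroxybenzylamine, also named 5-(aminomethyl)-3,4-dibromobenzene-1,2-diol | NCc1cc(O)c(O)c(Br)c1Br | intermediate
5 | succinic anhydride (oxolane-2,5-dione) | O=C1CCC(=O)O1 | starting material
6 | 4-[(2,3-dibromo-4,5-dihydroxybenzyl)amino]-4-oxobutanoic acid | O=C(O)CCC(=O)NCc1cc(O)c(O)c(Br)c1Br | target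

**Total step count:** 3
**Longest linear sequence:** 3 (1 → 2 → 4 → 6)

**Steps most likely to fail, in falling order of risk**

Most at risk is step 2. Zinc may partly remove bromine, zinc salts may cling to the catechol, and the free aminocatechol is awkward to isolate.
- The fallback sets out from 2 and comes back to the route at 4.
- It replaces dissolving-metal reduction of an oxime by a metal-free reductive amidation (ionic hydrogenation).
- Aldehyde 2 is stirred with tert-butyl carbamate, Et3SiH and TFA in MeCN at rt.
- The transient tert-butyl (E)-N-(2,3-dibromo-4,5-dihydroxybenzylidene)carbamate F1 takes up hydride in the flask.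
- This gives tert-butyl N-(2,3-dibromo-4,5-dihydroxybenzyl)carbamate F2, a neutral compound that can be purified on silica and cannot be alkylated twice.
- HCl in dioxane at rt then removes the Boc group, and neutralisation gives 4.

Second is step 1. The ring is deactivated, so the bromination may be slow. It may also give some C6 isomer or tribromide, or oxidise the free catechol.
- The fallback sets out from 1 and comes back at 2. It masks the catechol before the bromination.
- MeI and K2CO3 in DMF give 3-bromo-4,5-dimethoxybenzaldehyde F3, which cannot form a quinone.
- Br2 in AcOH at 60 °C then brominates para to the 5-OMe group, the site at which veratraldehyde itself reacts. The flanked 4-OMe group is twisted out of conjugation.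
- The product is 2,3-dibromo-4,5-dimethoxybenzaldehyde F4, which can be freed from any isomer by crystallisation or chromatography.
- BBr3 in CH2Cl2 (−78 °C to rt) cleaves both methyl ethers and gives 2.

Third is step 3. Possible problems are O-acylation, air oxidation, and purification of a very polar catechol acid.
- The fallback sets out from 4 and comes back at 6. It replaces anhydride opening by a carbodiimide coupling with a protected half-ester.
- Amine 4 is coupled with 4-tert-butoxy-4-oxobutanoic acid using EDC·HCl and HOBt in DMF.
- This gives tert-butyl 4-[(2,3-dibromo-4,5-dihydroxybenzyl)amino]-4-oxobutanoate F5, which is neutral and can be chromatographed.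
- TFA in CH2Cl2 at rt then frees the acid under non-oxidising, non-basic conditions and gives 6.

**Further compounds**
F1 | step 2 | tert-butyl (E)-N-(2,3-dibromo-4,5-dihydroxybenzylidene)carbamate | CC(C)(C)OC(=O)/N=C/c1cc(O)c(O)c(Br)c1Br
F2 | step 2 | tert-butyl N-(2,3-dibromo-4,5-dihydroxybenzyl)carbamate | CC(C)(C)OC(=O)NCc1cc(O)c(O)c(Br)c1Br
F3 | step 1 | 3-bromo-4,5-dimethoxybenzaldehyde | O=Cc1cc(OC)c(OC)c(Br)c1
F4 | step 1 | 2,3-dibromo-4,5-dimethoxybenzaldehyde | O=Cc1cc(OC)c(OC)c(Br)c1Br
F5 | step 3 | tert-butyl 4-[(2,3-dibromo-4,5-dihydroxybenzyl)amino]-4-oxobutanoate | CC(C)(C)OC(=O)CCC(=O)NCc1cc(O)c(O)c(Br)c1Br
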